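A closed, stirred vessel is charged with substrate, and molecules run round a ring: substrate to target, target to isomer of the product A, that to isomer of the product B, that back to substrate. Every step is reversible, and target has a side exit to isomer of the product C.

| setting | south-west | south | north-west |
|---|---|---|---|
| substrate | 0.40 M | 0.40 M | 0.40 M |
| temperature | 55 °C | 80 °C |  |
| time | 12 d | 12 d | 12 d |
| remark |  |  | at 55 °C until 8.0 d, from then on at 80 °C |

- which flask leads in amount of target, in percent of the substrate charged ("all alike" within 1.5 percentage points) (south-west / south / north-west / all alike)
- how much target is there at the end, in percent of the substrate charged: south-west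
- how much target is there at the end, in percent of the substrate charged: south
- how much target is there at the end, in percent of the substrate charged: north-west

- all constants are for 80 °C and move with temperature by the activation energies and enthalpies

    substrate ⇌ target (K1 = 2.3, k1 = 0.22 /h, Ea1 = 123 kJ/mol, ΔH1 = −1.00 kJ/mol)
    target ⇌ isomer of the product A (K2 = 16, k2 = 0.014 /h, Ea2 = 112 kJ/mol, ΔH2 = −59.0 kJ/mol)
    isomer of the product A ⇌ isomer of the product B (K3 = 0.79, k3 = 0.13 /h, Ea3 = 119 kJ/mol, ΔH3 = 24.0 kJ/mol)
    isomer of the product B ⇌ substrate (k4 = 0.0031 /h, Ea4 = 121 kJ/mol)
    target ⇌ isomer of the product C (K5 = 21, k5 = 0.0059 /h, Ea5 = 128 kJ/mol, ΔH5 = −8.00 kJ/mol)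
    (constants at 80 °C)

We follow one molecule and ask for its chances at each fork. At 55 °C a molecule of substrate can go to target or, running the ring backward, straight to isomer of the product B. The relaxation half-life 2.24 d and equilibrium constant 2.36 of the substrate–target step give its forward constant as 0.00905 /h. Scaling by activation energies, the backward path to isomer of the product B has 0.00993 /h. So 47.7 % of the molecules take the target branch at this fork.

How long does a molecule stay in target? It returns to substrate at 0.00383 /h and moves on at 9.79 × 10⁻⁴ /h, so 79.7 % of its departures go back to the fork. Counting the returns gives 9.68 d. This is the escape half-life: the half-life of a molecule in target against leaving the pair substrate and target. It is shorter than the 12 d of the run, and the fork share times the survivors after that time gives south-west a rough 20.2 % target.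

What happens at 80 °C? The same reckoning gives an escape half-life of 0.606 d, far shorter than the time. South therefore passes 19.8 escape half-lives, and the hot stretch of north-west 6.61. We expect south and north-west to end with what the ring returns: balance among its four members at 80 °C puts 3.33 % in target, less what has gone to isomer of the product C. Our rough figure for south-west is higher than that, so we expect south-west, under kinetic control, to lead.

The forecast names south-west, with 23 %, above our figure, then 2.7 % for south and 3.2 % for north-west, holding that at the higher temperature “target sits near its low equilibrium level of a few percent”.

The simulation puts south-west ahead, with 22.8 % target there, 2.66 % in south and 3.34 % in north-west.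

In south-west, with its escape half-life of 9.68 d, target stood at 31.1 % after 6.00 d beside 12.3 % substrate, and at 22.8 % after 12.0 d, while isomer of the product A reached 46.7 %. North-west ran the same course until 8.00 d, when it held 28.7 % target. Over the hot stretch, the escape half-life of 0.606 d leaves that target at 0.294 % of the charge, and north-west ended with 3.34 % target beside 49.7 % isomer of the product A.

The constants come from no measurement; the result is computed.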